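## Compound numbers used throughout

1 syringic acid; 2 benzyl ester of 3 (not isolated); 3 O-benzylsyringic acid; 4 its 2,6-dibromide; 5 the acid chloride of 4; 6 methoxyhydroquinone; 7 its bis(methoxymethyl) ether; 8 aryllithium from 7 (not isolated); 9 ring B methyl ketone; 10 lithium enolate of 9 (not isolated); 11 dibromo diketone (precursor of the key step); 12 5-bromoflavone (product of the key step); 13 5,7-dibenzyl ether; 14 5,7-diol with ring B still protected; 15 target. Structures are in the list after the steps.

## Analysis of the target

The target 15 is a flavone: a benzo ring A fused to a 4-pyranone ring C (4H-chromen-4-one), with aryl ring B on C2 and hydrogen on C3. Ring A is fully substituted (OH on C5 and C7, OMe on C6 and C8). Ring B carries OMe on C2' and OH on C3' and C6', so seven oxygens on two arenes have to end up as three methyl ethers and four free phenols. There is no stereocentre. The C2–C1' axis has OMe and OH on the ring B side but only C3–H and O1 on the other, so no stable axial chirality is expected. Three groups are sensitive: the 3',6'-hydroquinone of ring B oxidises in air to the quinone, fastest in base; ring C is opened by hydroxide attack at C2; and the C5 hydroxyl is hydrogen-bonded to the C4 carbonyl. The difficulty is to build the hexasubstituted ring A without any regiochemical doubt, and to form bonds next to ring B, which has both ortho positions occupied. The strategy rests on the local symmetry of ring A about the C4a–C7 axis: C6 and C8 both carry OMe, and C5 and C8a both carry oxygen (the hydroxyl and O1). C4, C4a and the oxygens on C6, C7 and C8 are therefore the skeleton of syringic acid 1, and its two equivalent positions ortho to the carboxyl group become C5 and C8a. The same symmetry makes acid-induced opening and re-closure of ring C (Wessely–Moser type) degenerate, so acid cannot scramble ring A.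

## Retrosynthetic reasoning

**15 ⇒ 14 ⇒ 13 (phenolic O–C bonds).** Only protecting-group bonds are cut at the end. The two acetals on O3' and O6' of 14 are removed last with acid; before that, the benzyl ethers on O5 and O7 of 13 are removed together by hydrogenolysis. Two kinds of protecting group are kept because each has a job. The acetals are the metalation directors used to make ring B. A benzyl ether is the simplest phenol mask on ring A that survives conversion of an acid into acid chloride 5. The forward steps must leave the C2–C3 double bond and the three methyl ethers untouched, and must release the ring B hydroquinone without oxidising it.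

**13 ⇒ 12 (C5–O).** The C5–O bond is cut back to the C5 bromide of 12. This bromide sits peri to the C4 carbonyl, which can hold a copper alkoxide next to it. The oxygen is introduced as a benzyl ether under copper catalysis rather than as a free hydroxyl with hot aqueous alkali, because alkali adds to C2 of ring C and opens it. The benzyl ether costs no extra step, since it leaves together with the one on O7.

**12 ⇒ 11 (C8a–O1, the key disconnection).** Cutting C8a–O1 opens ring C to diketone 11, in which ring A carries bromine on both carbons ortho to the acyl group. This cut is chosen because it turns the regiochemical problem of ring A into a symmetry argument: whichever bromide is displaced, the same flavone results, and the bromide that is left is exactly at C5. The forward reaction must arylate the enol oxygen on the ring B side, not carbon, and must stop after one substitution.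

**11 ⇒ 5 + 9 (C3–C4).** The diketone is cut between its methylene carbon and the ring A carbonyl, giving acid chloride 5 and enolate 10 of methyl ketone 9. This splits the molecule into two arenes of similar size. The other cut, C2–C3, would need an acid chloride of ring B, which the acetals would not survive. The forward reaction is a C-acylation of 10 at an acyl carbon shielded by two bromines.

**5 ⇒ 4 ⇒ 3 ⇒ 1 (two C–Br bonds, O7–benzyl).** Both bromines are removed to give acid 3, and the benzyl group is removed to give 1. The order is fixed by two facts. The free phenol of 1 would direct an electrophile to the carboxyl-bearing carbon, so benzylation comes first. An ester flanked by two bromines resists saponification, so ester 2 is hydrolysed before bromination. In 3 the only free ring positions are C2 and C6, each ortho to one methoxy group and para to the other, so double bromination has no regiochemical alternative.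

**9 ⇒ 7 ⇒ 6 (C1'–acyl).** The acetyl group is removed from ring B to give 7, in which the required carbon is the only one lying between two ether oxygens. Metalation directed by both neighbours (aryllithium 8) followed by acylation is the forward reaction. Electrophilic acylation would go para to the methoxy group, at the wrong carbon. The bis-acetal 7 comes from commercial 6 in one step.

## Alternatives that were turned down

**Alternative 1: ring A built onto a preformed pyranone by cyclobutenone ring expansion.** The disconnection cuts C8–C8a and C4a–C5, so ring A is made last. In the forward key step, heating cyclobutenone A2 opens the four-membered ring to a dienylketene, which closes by 6π electrocyclisation onto the pyranone C–H carbon and tautomerises to the 5,8-hydroquinone A1. In its favour, all four ring A oxygens arrive in one step, O6 and O7 are already differentiated, and no halogen has to be exchanged for oxygen; on that last point it is stronger than the chosen route. Against it, A2 has to be made by adding a metalated 2-aryl-4-pyranone, itself an electrophile that opens easily, to one of two nearly equivalent carbonyl groups of an unsymmetrical four-membered diester. Whether methyl ends up on O6 or O7 then depends on the small difference between a methoxy and a tert-butoxy group three atoms away. A1 is an electron-rich hydroquinone that oxidises readily, and it still needs selective methylation of O8 next to the chelated O5 hydroxyl and then removal of the tert-butyl group. The chosen route has no regiochemical decision in ring A at all and reaches its precursor from two cheap arenes in six steps.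

**Alternative 2: aryne insertion into an arylpropiolic acid.** The disconnection cuts C8a–O1, C4a–C4 and O1–C2 in one operation. In the forward key step, fluoride releases a triflyloxy aryne from the symmetric silyl bis-triflate A4. The carboxylate of A5 adds to it, the aryl anion attacks the ester carbonyl (acyl shift), and the resulting phenoxide closes onto the ynone to give triflate A3. In its favour, ring C is assembled in one flask and the C5 oxygen is already present as a triflate, whose S–O cleavage is easier than substitution of a C–Br bond; here it is stronger than the chosen route. Against it, A4 is a hexasubstituted benzene with no short route from a commercial compound. The aryne has a triflyloxy group on one side and a methoxy group on the other, and both steer a nucleophile to the far carbon, so the regiochemistry of carboxylate addition is contested. A5 has two ortho substituents and arylpropiolic acids decarboxylate easily, and five-membered closure to an aurone competes with six-membered closure. The chosen route offers a ring A building block in three steps and a closure whose regiochemistry is set by geometry alone.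

**Alternative 3: three-component carbonylative annulation.** The disconnection cuts C4a–C4, C4–C3 and O1–C2. In the forward key step, a palladium-catalysed carbonylative Sonogashira coupling of iodoresorcinol A7 with alkyne A8 gives an ortho-hydroxyaryl ynone, which an amine base closes in the six-membered mode to A6. In its favour, this is the most convergent plan, either hydroxyl of the symmetric A7 can close, and the C5 hydroxyl is free at once. A6 is only two deprotections from the target, a shorter endgame than the chosen one. Against it, A7 is a pentaoxygenated iodoarene with two free phenols: oxidative addition is slow, it is prone to oxidation to a quinone and to loss of iodine, and it has no short synthesis. A8 needs extra steps, carbonylation under pressure is required, and closure to an aurone competes. The chosen route keeps every intermediate as a stable, fully etherified arene made from cheap, symmetric material, and pays for this with one extra C–O coupling.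

Key step: step 7

Assumption: rotation about the C2–C1' bond is taken to be fast at room temperature in the target and in all intermediates, so no axial stereochemistry has to be set.

## Route

Step 1
Reactants: 1 syringic acid (4-hydroxy-3,5-dimethoxybenzoic acid)
Product: 3 4-(benzyloxy)-3,5-dimethoxybenzoic acid, via benzyl ester 2 (not isolated)
Conditions: BnBr (2.4 equiv), K2CO3 (3 equiv), DMF, 60 °C; then 2 M NaOH, MeOH, 70 °C; HCl to pH 2
Reagents that add atoms: benzyl bromide, BrCc1ccccc1
Why: Williamson O-alkylation of the phenoxide and the carboxylate, then saponification of the unhindered benzyl ester in the same flask; the aryl benzyl ether is inert to hydroxide.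

Step 2
Reactants: 3 4-(benzyloxy)-3,5-dimethoxybenzoic acid
Product: 4 4-(benzyloxy)-2,6-dibromo-3,5-dimethoxybenzoic acid
Conditions: NBS (2.3 equiv), MeCN, 25 → 60 °C, dark
Reagents that add atoms: N-bromosuccinimide, O=C1CCC(=O)N1Br
Why: Electrophilic aromatic bromination; C2 and C6 are the only free positions and each is ortho to one methoxy group and para to the other. The benzyl ring is far less electron-rich and should be left alone in the dark, and no strong acid is generated that could cleave the benzyl ether.

Step 3
Reactants: 4 4-(benzyloxy)-2,6-dibromo-3,5-dimethoxybenzoic acid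
Product: 5 4-(benzyloxy)-2,6-dibromo-3,5-dimethoxybenzoyl chloride
Conditions: (COCl)2 (1.5 equiv), DMF (cat.), CH2Cl2, 0 °C → rt; evaporate, use crude
Reagents that add atoms: oxalyl chloride, O=C(Cl)C(Cl)=O
Why: Acid chloride formation through the Vilsmeier-type chloroiminium catalyst; the chloride is needed because an ester flanked by two bromines would not acylate an enolate, and the benzyl and methyl ethers tolerate the conditions.

Step 4
Reactants: 6 methoxyhydroquinone (2-methoxybenzene-1,4-diol)
Product: 7 2-methoxy-1,4-bis(methoxymethoxy)benzene
Conditions: MOMCl (2.6 equiv), i-Pr2NEt (3.2 equiv), CH2Cl2, 0 °C → rt, argon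
Reagents that add atoms: chloromethyl methyl ether, COCCl
Why: O-alkylation of both phenols with the reactive α-chloro ether under amine base; working under argon keeps the hydroquinone from oxidising before it is capped.

Step 5
Reactants: 7 2-methoxy-1,4-bis(methoxymethoxy)benzene
Product: 9 1-[2-methoxy-3,6-bis(methoxymethoxy)phenyl]ethan-1-one, via aryllithium 8 (not isolated)
Conditions: n-BuLi (1.15 equiv), TMEDA, THF, −78 → 0 °C; then MeC(O)N(OMe)Me, −78 °C → rt; aq. NH4Cl
Reagents that add atoms: N-methoxy-N-methylacetamide, CC(=O)N(C)OC; n-butyllithium, [Li]CCCC (lithium of intermediate 8 only)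
Why: Directed ortho-metalation at C3 of 7, the only carbon flanked by two coordinating ether oxygens (methoxy and methoxymethoxy), followed by a Weinreb ketone synthesis, in which the chelated tetrahedral adduct prevents double addition.

Step 6
Reactants: 9 1-[2-methoxy-3,6-bis(methoxymethoxy)phenyl]ethan-1-one; 5 4-(benzyloxy)-2,6-dibromo-3,5-dimethoxybenzoyl chloride
Product: 11 1-[4-(benzyloxy)-2,6-dibromo-3,5-dimethoxyphenyl]-3-[2-methoxy-3,6-bis(methoxymethoxy)phenyl]propane-1,3-dione, via lithium enolate 10 (not isolated)
Conditions: 9, LiN(SiMe3)2 (2.2 equiv), THF, −78 °C; then 5 (1.05 equiv), −78 → 0 °C; aq. NH4Cl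
Reagents that add atoms: lithium bis(trimethylsilyl)amide, [Li]N([Si](C)(C)C)[Si](C)(C)C (lithium of intermediate 10 only)
Why: Crossed Claisen-type C-acylation of a methyl ketone lithium enolate with an aroyl chloride; the second equivalent of base deprotonates the more acidic diketone as it forms and so prevents proton transfer to unreacted enolate. The amide base does not exchange with the aryl bromides.

Step 7
Reactants: 11 1-[4-(benzyloxy)-2,6-dibromo-3,5-dimethoxyphenyl]-3-[2-methoxy-3,6-bis(methoxymethoxy)phenyl]propane-1,3-dione
Product: 12 7-(benzyloxy)-5-bromo-6,8-dimethoxy-2-[2-methoxy-3,6-bis(methoxymethoxy)phenyl]-4H-chromen-4-one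
Conditions: CuI (10 mol %), 1,10-phenanthroline (20 mol %), Cs2CO3 (2.0 equiv), 1,4-dioxane (0.03 M), 100 °C, argon
Reagents that add atoms: none
Why: Cs2CO3 converts the diketone into its enolate, which replaces iodide on (phen)CuI and binds copper through the oxygen on the carbon that carries ring B, the future O1. Monovalent copper then inserts into one of the two homotopic ortho C–Br bonds, and C–O reductive elimination from the trivalent aryl copper alkoxide forms C8a–O1 and regenerates the catalyst. The closest known reaction is the copper-catalysed intramolecular Ullmann-type O-arylation of 1-(2-haloaryl)-1,3-diketones to chromones and flavones, helped by the same chelation that drives the Hurtley arylation. Ring C closes in a formal 6-exo-trig mode, the enol oxygen attacking an sp2 aryl carbon whose bromide lies outside the new ring, by way of a seven-membered copper metallacycle. No stereocentre is formed. Oxygen arylation is secured because the central carbon and the ring A carbonyl oxygen could reach a bromide only through four-membered rings. Single substitution is secured because closure consumes the enolate, the C5 bromide then has no internal nucleophile, and dilution disfavours intermolecular arylation. The two ortho bromines twist the ring A carbonyl out of the arene plane, which holds the enolate oxygen above C8a; dioxane is used instead of an amide solvent so that no amine is present to open the new pyranone.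

Step 8
Reactants: 12 7-(benzyloxy)-5-bromo-6,8-dimethoxy-2-[2-methoxy-3,6-bis(methoxymethoxy)phenyl]-4H-chromen-4-one
Product: 13 5,7-bis(benzyloxy)-6,8-dimethoxy-2-[2-methoxy-3,6-bis(methoxymethoxy)phenyl]-4H-chromen-4-one
Conditions: CuI (20 mol %), 3,4,7,8-tetramethyl-1,10-phenanthroline (40 mol %), Cs2CO3 (2.0 equiv), BnOH (5 equiv), toluene, 110 °C, argon
Reagents that add atoms: benzyl alcohol, OCc1ccccc1
Why: Copper-catalysed Ullmann-type C–O coupling of an aryl bromide with a primary alcohol; the peri C4 carbonyl can coordinate the copper alkoxide and deliver it to C5. Copper-mediated alkoxide exchange on bromoflavones is established, and the water-free carbonate conditions avoid hydroxide attack at C2 of ring C.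

Step 9
Reactants: 13 5,7-bis(benzyloxy)-6,8-dimethoxy-2-[2-methoxy-3,6-bis(methoxymethoxy)phenyl]-4H-chromen-4-one
Product: 14 5,7-dihydroxy-6,8-dimethoxy-2-[2-methoxy-3,6-bis(methoxymethoxy)phenyl]-4H-chromen-4-one
Conditions: H2 (1 atm), palladium on carbon (10 % Pd/C), EtOAc–MeOH, rt
Reagents that add atoms: none
Why: Hydrogenolysis of both aryl benzyl ethers in one operation; under these mild conditions the conjugated, tetrasubstituted-like C2–C3 double bond of a flavone and the acetals are normally untouched, and no halogen is left in the molecule.

Step 10
Reactants: 14 5,7-dihydroxy-6,8-dimethoxy-2-[2-methoxy-3,6-bis(methoxymethoxy)phenyl]-4H-chromen-4-one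
Product: 15 5,7-dihydroxy-2-(3,6-dihydroxy-2-methoxyphenyl)-6,8-dimethoxy-4H-chromen-4-one (5,7,3',6'-tetrahydroxy-6,8,2'-trimethoxyflavone)
Conditions: HCl (2 M in MeOH), MeOH–THF, 45 °C, argon, degassed solvents
Reagents that add atoms: none
Why: Acid-catalysed acetal exchange removes both methoxymethyl groups, with methanol trapping the oxocarbenium ion as a volatile acetal; the methyl ethers are stable, any acid-induced opening of ring C re-closes to the same flavone because ring A is symmetric, and oxygen is excluded to protect the hydroquinone.

## Compound list

1 | syringic acid (4-hydroxy-3,5-dimethoxybenzoic acid) | COc1cc(C(=O)O)cc(OC)c1O | starting material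
2 | benzyl 4-(benzyloxy)-3,5-dimethoxybenzoate | COc1cc(C(=O)OCc2ccccc2)cc(OC)c1OCc1ccccc1 | intermediate (not isolated)
3 | 4-(benzyloxy)-3,5-dimethoxybenzoic acid | COc1cc(C(=O)O)cc(OC)c1OCc1ccccc1 | intermediate
4 | 4-(benzyloxy)-2,6-dibromo-3,5-dimethoxybenzoic acid | COc1c(Br)c(C(=O)O)c(Br)c(OC)c1OCc1ccccc1 | intermediate
5 | 4-(benzyloxy)-2,6-dibromo-3,5-dimethoxybenzoyl chloride | COc1c(Br)c(C(Cl)=O)c(Br)c(OC)c1OCc1ccccc1 | intermediate
6 | methoxyhydroquinone (2-methoxybenzene-1,4-diol) | COc1cc(O)ccc1O | starting material
7 | 2-methoxy-1,4-bis(methoxymethoxy)benzene | COCOc1ccc(OCOC)c(OC)c1 | intermediate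
8 | [2-methoxy-3,6-bis(methoxymethoxy)phenyl]lithium | [Li]c1c(OC)c(OCOC)ccc1OCOC | intermediate (not isolated)
9 | 1-[2-methoxy-3,6-bis(methoxymethoxy)phenyl]ethan-1-one | CC(=O)c1c(OC)c(OCOC)ccc1OCOC | intermediate
10 | lithium 1-[2-methoxy-3,6-bis(methoxymethoxy)phenyl]ethen-1-olate | [Li]OC(=C)c1c(OC)c(OCOC)ccc1OCOC | intermediate (not isolated)
11 | 1-[4-(benzyloxy)-2,6-dibromo-3,5-dimethoxyphenyl]-3-[2-methoxy-3,6-bis(methoxymethoxy)phenyl]propane-1,3-dione | COCOc1ccc(OCOC)c(OC)c1C(=O)CC(=O)c1c(Br)c(OC)c(OCc2ccccc2)c(OC)c1Br | intermediate
12 | 7-(benzyloxy)-5-bromo-6,8-dimethoxy-2-[2-methoxy-3,6-bis(methoxymethoxy)phenyl]-4H-chromen-4-one | COCOc1ccc(OCOC)c(OC)c1-c1cc(=O)c2c(Br)c(OC)c(OCc3ccccc3)c(OC)c2o1 | intermediate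
13 | 5,7-bis(benzyloxy)-6,8-dimethoxy-2-[2-methoxy-3,6-bis(methoxymethoxy)phenyl]-4H-chromen-4-one | COCOc1ccc(OCOC)c(OC)c1-c1cc(=O)c2c(OCc3ccccc3)c(OC)c(OCc3ccccc3)c(OC)c2o1 | intermediate
14 | 5,7-dihydroxy-6,8-dimethoxy-2-[2-methoxy-3,6-bis(methoxymethoxy)phenyl]-4H-chromen-4-one | COCOc1ccc(OCOC)c(OC)c1-c1cc(=O)c2c(O)c(OC)c(O)c(OC)c2o1 | intermediate
15 | 5,7-dihydroxy-2-(3,6-dihydroxy-2-methoxyphenyl)-6,8-dimethoxy-4H-chromen-4-one | COc1c(O)ccc(O)c1-c1cc(=O)c2c(O)c(OC)c(O)c(OC)c2o1 | target

## Step count and least certain steps

Total: 10 steps. Longest linear sequence: 8 steps (steps 1, 2, 3, 6, 7, 8, 9, 10 from syringic acid 1); the ring B branch (steps 4 and 5) joins at step 6.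

**Step 7 (key step).** The most likely failure is slow insertion of copper into a C–Br bond that is flanked by the C8 methoxy group and the twisted acyl group. Base-induced retro-Claisen fragmentation of the diketone and reductive loss of bromine would then compete, and at high conversion intermolecular O-arylation at the remaining bromide could start. The fallback changes the electrophile rather than the catalyst. It sets out from 3: double iodination (NIS, catalytic CF3CO2H, MeCN) should give 4-(benzyloxy)-2,6-diiodo-3,5-dimethoxybenzoic acid F1. Oxalyl chloride converts F1 into the acid chloride F2, and acylation of enolate 10 as in step 6 gives the diiodo diketone F3. The far more reactive C–I bond should allow the same CuI, 1,10-phenanthroline and Cs2CO3 closure at 60–70 °C, giving the 5-iodoflavone F4. Copper-catalysed coupling of F4 with benzyl alcohol, as in step 8 but at lower temperature, returns to the route at 13.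

**Step 6.** The enolate may be acylated on oxygen instead of carbon, or attack at the carbonyl shielded by two bromines may be so slow that enolate 10 condenses with unreacted ketone 9. The fallback replaces acylation by aldol addition and oxidation. It sets out from 5: reduction with LiAlH(OtBu)3 in THF at −78 °C should give 4-(benzyloxy)-2,6-dibromo-3,5-dimethoxybenzaldehyde F5. Addition of enolate 10 at −78 °C gives the racemic β-hydroxy ketone F6, and Dess–Martin periodinane oxidises F6 to the diketone, returning at 11.

**Step 8.** The bromide may be reduced to C–H by hydride transfer from the copper-bound benzylic alkoxide, or coupling may not turn over at a carbon with two ortho substituents. The fallback goes through boron. It sets out from 12: Miyaura borylation (Pd(OAc)2, SPhos, bis(pinacolato)diboron, KOAc, dioxane, 90 °C) gives the C5 pinacol boronate F7, and oxidation with NaBO3·4H2O in THF–water gives 7-(benzyloxy)-5-hydroxy-6,8-dimethoxy-2-[2-methoxy-3,6-bis(methoxymethoxy)phenyl]-4H-chromen-4-one F8. Hydrogenolysis of F8 under the conditions of step 9 returns to the route at 14.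

**Step 5.** The hindered aryllithium may take a proton from the acetyl group of the amide instead of adding to it, which returns 7, or some metalation may occur at the carbons next to only one ether oxygen. The fallback uses an electrophile that cannot be enolised. It sets out from 8: quenching with DMF gives 2-methoxy-3,6-bis(methoxymethoxy)benzaldehyde F9, which can be freed of regioisomers at this stage. MeMgBr adds to F9 to give the racemic carbinol F10, and Dess–Martin oxidation of F10 returns at 9.

**Step 10.** The liberated hydroquinone may oxidise to the quinone during work-up, and the methoxymethyl cation may alkylate the free ring B positions C4' and C5'. The fallback reverses the order of the two deprotections so that the last operation is reductive and neutral. It sets out from 13: methanolic HCl removes the acetals first and gives 5,7-bis(benzyloxy)-2-(3,6-dihydroxy-2-methoxyphenyl)-6,8-dimethoxy-4H-chromen-4-one F11. Hydrogenolysis of F11 over Pd/C then gives the target, returning at 15; any quinone formed on the way is reduced back under hydrogen.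

## Further compounds

F1 | step 7 | 4-(benzyloxy)-2,6-diiodo-3,5-dimethoxybenzoic acid | COc1c(I)c(C(=O)O)c(I)c(OC)c1OCc1ccccc1
F2 | step 7 | 4-(benzyloxy)-2,6-diiodo-3,5-dimethoxybenzoyl chloride | COc1c(I)c(C(Cl)=O)c(I)c(OC)c1OCc1ccccc1
F3 | step 7 | 1-[4-(benzyloxy)-2,6-diiodo-3,5-dimethoxyphenyl]-3-[2-methoxy-3,6-bis(methoxymethoxy)phenyl]propane-1,3-dione | COCOc1ccc(OCOC)c(OC)c1C(=O)CC(=O)c1c(I)c(OC)c(OCc2ccccc2)c(OC)c1I
F4 | step 7 | 7-(benzyloxy)-5-iodo-6,8-dimethoxy-2-[2-methoxy-3,6-bis(methoxymethoxy)phenyl]-4H-chromen-4-one | COCOc1ccc(OCOC)c(OC)c1-c1cc(=O)c2c(I)c(OC)c(OCc3ccccc3)c(OC)c2o1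
F5 | step 6 | 4-(benzyloxy)-2,6-dibromo-3,5-dimethoxybenzaldehyde | COc1c(Br)c(C=O)c(Br)c(OC)c1OCc1ccccc1
F6 | step 6 | 3-[4-(benzyloxy)-2,6-dibromo-3,5-dimethoxyphenyl]-3-hydroxy-1-[2-methoxy-3,6-bis(methoxymethoxy)phenyl]propan-1-one (racemic) | COCOc1ccc(OCOC)c(OC)c1C(=O)CC(O)c1c(Br)c(OC)c(OCc2ccccc2)c(OC)c1Br
F7 | step 8 | 7-(benzyloxy)-6,8-dimethoxy-2-[2-methoxy-3,6-bis(methoxymethoxy)phenyl]-5-(4,4,5,5-tetramethyl-1,3,2-dioxaborolan-2-yl)-4H-chromen-4-one | COCOc1ccc(OCOC)c(OC)c1-c1cc(=O)c2c(B3OC(C)(C)C(C)(C)O3)c(OC)c(OCc3ccccc3)c(OC)c2o1
F8 | step 8 | 7-(benzyloxy)-5-hydroxy-6,8-dimethoxy-2-[2-methoxy-3,6-bis(methoxymethoxy)phenyl]-4H-chromen-4-one | COCOc1ccc(OCOC)c(OC)c1-c1cc(=O)c2c(O)c(OC)c(OCc3ccccc3)c(OC)c2o1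
F9 | step 5 | 2-methoxy-3,6-bis(methoxymethoxy)benzaldehyde | COCOc1ccc(OCOC)c(OC)c1C=O
F10 | step 5 | 1-[2-methoxy-3,6-bis(methoxymethoxy)phenyl]ethan-1-ol (racemic) | COCOc1ccc(OCOC)c(OC)c1C(C)O
F11 | step 10 | 5,7-bis(benzyloxy)-2-(3,6-dihydroxy-2-methoxyphenyl)-6,8-dimethoxy-4H-chromen-4-one | COc1c(O)ccc(O)c1-c1cc(=O)c2c(OCc3ccccc3)c(OC)c(OCc3ccccc3)c(OC)c2o1
A1 | alternative 1 | 7-tert-butoxy-5,8-dihydroxy-6-methoxy-2-[2-methoxy-3,6-bis(methoxymethoxy)phenyl]-4H-chromen-4-one | COCOc1ccc(OCOC)c(OC)c1-c1cc(=O)c2c(O)c(OC)c(OC(C)(C)C)c(O)c2o1
A2 | alternative 1 | 2-tert-butoxy-4-hydroxy-3-methoxy-4-{6-[2-methoxy-3,6-bis(methoxymethoxy)phenyl]-4-oxo-4H-pyran-3-yl}cyclobut-2-en-1-one (racemic) | COCOc1ccc(OCOC)c(OC)c1-c1cc(=O)c(co1)C1(O)C(OC)=C(OC(C)(C)C)C1=O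
A3 | alternative 2 | 7-(benzyloxy)-6,8-dimethoxy-2-[2-methoxy-3,6-bis(methoxymethoxy)phenyl]-4-oxo-4H-chromen-5-yl trifluoromethanesulfonate | COCOc1ccc(OCOC)c(OC)c1-c1cc(=O)c2c(OS(=O)(=O)C(F)(F)F)c(OC)c(OCc3ccccc3)c(OC)c2o1
A4 | alternative 2 | 5-(benzyloxy)-4,6-dimethoxy-2-(trimethylsilyl)-1,3-phenylene bis(trifluoromethanesulfonate) | C[Si](C)(C)c1c(OS(=O)(=O)C(F)(F)F)c(OC)c(OCc2ccccc2)c(OC)c1OS(=O)(=O)C(F)(F)F
A5 | alternative 2 | 3-[2-methoxy-3,6-bis(methoxymethoxy)phenyl]prop-2-ynoic acid | COCOc1ccc(OCOC)c(OC)c1C#CC(=O)O
A6 | alternative 3 | 7-(benzyloxy)-5-hydroxy-6,8-dimethoxy-2-[2-methoxy-3,6-bis(methoxymethoxy)phenyl]-4H-chromen-4-one | COCOc1ccc(OCOC)c(OC)c1-c1cc(=O)c2c(O)c(OC)c(OCc3ccccc3)c(OC)c2o1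
A7 | alternative 3 | 5-(benzyloxy)-2-iodo-4,6-dimethoxybenzene-1,3-diol | Oc1c(I)c(O)c(OC)c(OCc2ccccc2)c1OC
A8 | alternative 3 | 2-ethynyl-3-methoxy-1,4-bis(methoxymethoxy)benzene | C#Cc1c(OC)c(OCOC)ccc1OCOC
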